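**Retrosynthetic overview**
- The stilbene C(aryl)–C(vinyl) bond is cut by a Heck disconnection into a 7-bromo-1,4-benzodioxane and 3,5-diacetoxystyrene; all MOM and acetyl groups fall in one final acid methanolysis.
- The CH2OH carbon is what is left of a glyceraldehyde-derived dioxolane after one-carbon excision (periodic acid, then borohydride). That dioxolane centre, bought as (S)-glyceraldehyde acetonide, is the only source of chirality.
- The 1,4-dioxane ring is formed by an inverse-demand hetero-Diels–Alder reaction of a 5-bromo-3-(MOM-oxy)-o-quinone (O=C–C=O as 4π) with an (E)-styryl dioxolane (2π). This sets C2 and C3 trans, under control of the dioxolane centre.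
- The dienophile comes from a Heck reaction of MOM-protected 4-bromosyringol with (R)-vinyl dioxolane. The quinone comes from Ag2O oxidation of the catechol made by Dakin oxidation of 3-O-MOM-5-bromo-2,3-dihydroxybenzaldehyde.
- Ring order: both benzene rings are bought; the dioxane ring is the only ring formed (step 6 of 9).

Assumption: (S)-glyceraldehyde acetonide (L-ascorbic acid series), 5-bromo-2,3-dihydroxybenzaldehyde and 3,5-diacetoxystyrene are taken as catalogue compounds.

Numbering used in all benzodioxane names: O1, C2 (aryl-bearing), C3, O4, C5 (oxygenated), C7 (Br or styryl).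

**Step 1**
Reactants: 1 4-bromo-2,6-dimethoxyphenol
Product: 2 5-bromo-1,3-dimethoxy-2-(methoxymethoxy)benzene
Conditions: NaH, MOMCl, DMF, 0 °C → rt
Reagents that add atoms: chloromethyl methyl ether (MOMCl), COCCl
Why: Williamson-type O-alkylation of the sodium phenoxide by the very reactive α-chloro ether protects the phenol as an electron-donating, base-stable acetal.

**Step 2**
Reactants: 3 (S)-2,2-dimethyl-1,3-dioxolane-4-carbaldehyde [(S)-glyceraldehyde acetonide]
Product: 4 (R)-4-ethenyl-2,2-dimethyl-1,3-dioxolane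
Conditions: Ph3PCH3Br, KHMDS, THF, −78 °C → rt; distil
Reagents that add atoms: methyltriphenylphosphonium bromide (delivers CH2 as its ylide), C[P+](c1ccccc1)(c1ccccc1)c1ccccc1.[Br-]
Why: Wittig methylenation with a salt-free non-stabilised ylide at low temperature leaves the α-alkoxy stereocentre untouched (S → R is only a CIP priority change).

**Step 3**
Reactants: 2 5-bromo-1,3-dimethoxy-2-(methoxymethoxy)benzene; 4 (R)-4-ethenyl-2,2-dimethyl-1,3-dioxolane (2.5 equiv)
Product: 5 (4R)-4-[(E)-2-[3,5-dimethoxy-4-(methoxymethoxy)phenyl]ethenyl]-2,2-dimethyl-1,3-dioxolane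
Conditions: Pd(OAc)2 (5 mol %), P(o-tol)3 (10 mol %), n-Bu4NBr, K2CO3, DMF, 95 °C, sealed tube
Reagents that add atoms: none
Why: Mizoroki–Heck arylation at the terminal alkene carbon followed by syn β-hydride elimination toward the benzylic position gives the conjugated (E)-styrene without touching the allylic stereocentre.

**Step 4**
Reactants: 6 5-bromo-2,3-dihydroxybenzaldehyde
Product: 7 5-bromo-2-hydroxy-3-(methoxymethoxy)benzaldehyde
Conditions: NaH (2.2 equiv), DMF, 0 °C; MOMCl (1.0 equiv), 0 °C → rt; cold 1 M HCl to pH 6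
Reagents that add atoms: chloromethyl methyl ether (MOMCl), COCCl
Why: In the dianion the 2-phenoxide is chelated and conjugated to the formyl group, so regioselective O-alkylation occurs at the more nucleophilic 3-phenoxide.

**Step 5**
Reactants: 7 5-bromo-2-hydroxy-3-(methoxymethoxy)benzaldehyde
Product: 9 5-bromo-3-(methoxymethoxy)benzene-1,2-diol, via aryl formate 8 (not isolated)
Conditions: 30% H2O2 (1.05 equiv), NaOH (1.1 equiv), THF–H2O, 0 °C, N2; then pH 5 buffer
Reagents that add atoms: hydrogen peroxide, OO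
Why: Dakin oxidation of the o-hydroxybenzaldehyde (aryl migration in the peroxide adduct, then hydrolysis of the formate) turns CHO into OH and gives the catechol with the third oxygen already protected.

**Step 6**
Reactants: 9 5-bromo-3-(methoxymethoxy)benzene-1,2-diol (2 equiv, added over 6 h); 5 (4R)-4-[(E)-2-[3,5-dimethoxy-4-(methoxymethoxy)phenyl]ethenyl]-2,2-dimethyl-1,3-dioxolane
Product: 11 (2S,3R)-7-bromo-2-[3,5-dimethoxy-4-(methoxymethoxy)phenyl]-3-[(4S)-2,2-dimethyl-1,3-dioxolan-4-yl]-5-(methoxymethoxy)-2,3-dihydro-1,4-benzodioxine, via o-quinone 10 (not isolated)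
Conditions: Ag2O (3 equiv), 4 Å MS, toluene, rt, dark; chromatography
Reagents that add atoms: none
Why: In this inverse-electron-demand hetero-Diels–Alder reaction the O=C–C=O unit of the o-quinone adds suprafacially to the (E)-styrene (E → 2,3-trans), with the non-benzylic alkene carbon bonding to the oxygen of the more electrophilic carbonyl next to C–OMOM and the benzylic carbon to the other oxygen; the quinone approaches anti to the dioxolane C4–C5 bond with the allylic C–O "inside" (inside-alkoxy model), so the bought centre sets C2 as S and C3 as R (estimated dr about 3–5:1, minor diastereomer removed by chromatography).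

**Step 7**
Reactants: 11 (2S,3R)-7-bromo-2-[3,5-dimethoxy-4-(methoxymethoxy)phenyl]-3-[(4S)-2,2-dimethyl-1,3-dioxolan-4-yl]-5-(methoxymethoxy)-2,3-dihydro-1,4-benzodioxine
Product: 14 [(2S,3S)-7-bromo-2-[3,5-dimethoxy-4-(methoxymethoxy)phenyl]-5-(methoxymethoxy)-2,3-dihydro-1,4-benzodioxin-3-yl]methanol, via diol 12 (not isolated), via aldehyde 13 (not isolated)
Conditions: H5IO6 (1.5 equiv), EtOAc, 0 °C → rt; aq NaHCO3 wash; crude aldehyde, NaBH4, EtOH–THF, 0 °C
Reagents that add atoms: none
Why: Periodic acid (pKa about 3.3, mild enough for aryl MOM ethers) hydrolyses the terminal acetonide and cleaves the freed 1,2-diol in one pot (Malaprade glycol cleavage) and borohydride reduces the aldehyde at once; C2 is untouched and C3 keeps its configuration (S only by CIP priority) because the trans aldehyde is the thermodynamic epimer.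

**Step 8**
Reactants: 14 [(2S,3S)-7-bromo-2-[3,5-dimethoxy-4-(methoxymethoxy)phenyl]-5-(methoxymethoxy)-2,3-dihydro-1,4-benzodioxin-3-yl]methanol; 15 3,5-diacetoxystyrene (5-ethenyl-1,3-phenylene diacetate)
Product: 16 5-[(E)-2-[(2S,3S)-2-[3,5-dimethoxy-4-(methoxymethoxy)phenyl]-3-(hydroxymethyl)-5-(methoxymethoxy)-2,3-dihydro-1,4-benzodioxin-7-yl]ethenyl]-1,3-phenylene diacetate
Conditions: Pd(OAc)2 (5 mol %), P(o-tol)3 (10 mol %), Et3N, DMF, 100 °C, BHT (trace)
Reagents that add atoms: none
Why: Mizoroki–Heck coupling of the unhindered aryl bromide with the styrene gives the (E)-stilbene by syn insertion and syn β-hydride elimination, with no effect on the two sp3 stereocentres; any acetyl scrambling onto the primary alcohol is erased in step 9.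

**Step 9**
Reactants: 16 5-[(E)-2-[(2S,3S)-2-[3,5-dimethoxy-4-(methoxymethoxy)phenyl]-3-(hydroxymethyl)-5-(methoxymethoxy)-2,3-dihydro-1,4-benzodioxin-7-yl]ethenyl]-1,3-phenylene diacetate
Product: 17 (2S,3S)-7-[(E)-2-(3,5-dihydroxyphenyl)ethenyl]-2-(4-hydroxy-3,5-dimethoxyphenyl)-3-(hydroxymethyl)-2,3-dihydro-1,4-benzodioxin-5-ol
Conditions: 1.25 M HCl in MeOH, 40 °C, Ar; NaHCO3 quench
Reagents that add atoms: none
Why: Acid-catalysed acetal exchange removes both MOM groups as dimethoxymethane and acid transesterification removes both acetates as methyl acetate, under conditions too mild to ionise the cyclic benzylic aryl ether.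

**Compound list**
1 | 4-bromo-2,6-dimethoxyphenol | COc1cc(Br)cc(OC)c1O | starting material
2 | 5-bromo-1,3-dimethoxy-2-(methoxymethoxy)benzene | COCOc1c(OC)cc(Br)cc1OC | intermediate
3 | (S)-2,2-dimethyl-1,3-dioxolane-4-carbaldehyde | CC1(C)OC[C@@H](C=O)O1 | starting material
4 | (R)-4-ethenyl-2,2-dimethyl-1,3-dioxolane | CC1(C)OC[C@@H](C=C)O1 | intermediate
5 | (4R)-4-[(E)-2-[3,5-dimethoxy-4-(methoxymethoxy)phenyl]ethenyl]-2,2-dimethyl-1,3-dioxolane | CC1(C)OC[C@@H](/C=C/c2cc(OC)c(OCOC)c(OC)c2)O1 | intermediate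
6 | 5-bromo-2,3-dihydroxybenzaldehyde | O=Cc1cc(Br)cc(O)c1O | starting material
7 | 5-bromo-2-hydroxy-3-(methoxymethoxy)benzaldehyde | COCOc1cc(Br)cc(C=O)c1O | intermediate
8 | 5-bromo-2-hydroxy-3-(methoxymethoxy)phenyl formate | COCOc1cc(Br)cc(OC=O)c1O | intermediate
9 | 5-bromo-3-(methoxymethoxy)benzene-1,2-diol | COCOc1cc(Br)cc(O)c1O | intermediate
10 | 5-bromo-3-(methoxymethoxy)cyclohexa-3,5-diene-1,2-dione | COCOC1=CC(Br)=CC(=O)C1=O | intermediate
11 | (2S,3R)-7-bromo-2-[3,5-dimethoxy-4-(methoxymethoxy)phenyl]-3-[(4S)-2,2-dimethyl-1,3-dioxolan-4-yl]-5-(methoxymethoxy)-2,3-dihydro-1,4-benzodioxine | COCOc1c(OC)cc([C@@H]2Oc3cc(Br)cc(OCOC)c3O[C@H]2[C@@H]4COC(C)(C)O4)cc1OC | intermediate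
12 | (1S)-1-[(2S,3S)-7-bromo-2-[3,5-dimethoxy-4-(methoxymethoxy)phenyl]-5-(methoxymethoxy)-2,3-dihydro-1,4-benzodioxin-3-yl]ethane-1,2-diol | COCOc1c(OC)cc([C@@H]2Oc3cc(Br)cc(OCOC)c3O[C@H]2[C@@H](O)CO)cc1OC | intermediate
13 | (2S,3R)-7-bromo-2-[3,5-dimethoxy-4-(methoxymethoxy)phenyl]-5-(methoxymethoxy)-2,3-dihydro-1,4-benzodioxine-3-carbaldehyde | COCOc1c(OC)cc([C@@H]2Oc3cc(Br)cc(OCOC)c3O[C@H]2C=O)cc1OC | intermediate
14 | [(2S,3S)-7-bromo-2-[3,5-dimethoxy-4-(methoxymethoxy)phenyl]-5-(methoxymethoxy)-2,3-dihydro-1,4-benzodioxin-3-yl]methanol | COCOc1c(OC)cc([C@@H]2Oc3cc(Br)cc(OCOC)c3O[C@H]2CO)cc1OC | intermediate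
15 | 3,5-diacetoxystyrene (5-ethenyl-1,3-phenylene diacetate) | CC(=O)Oc1cc(C=C)cc(OC(C)=O)c1 | starting material
16 | 5-[(E)-2-[(2S,3S)-2-[3,5-dimethoxy-4-(methoxymethoxy)phenyl]-3-(hydroxymethyl)-5-(methoxymethoxy)-2,3-dihydro-1,4-benzodioxin-7-yl]ethenyl]-1,3-phenylene diacetate | COCOc1c(OC)cc([C@@H]2Oc3cc(/C=C/c4cc(OC(C)=O)cc(OC(C)=O)c4)cc(OCOC)c3O[C@H]2CO)cc1OC | intermediate
17 | (2S,3S)-7-[(E)-2-(3,5-dihydroxyphenyl)ethenyl]-2-(4-hydroxy-3,5-dimethoxyphenyl)-3-(hydroxymethyl)-2,3-dihydro-1,4-benzodioxin-5-ol | COc1cc([C@@H]2Oc3cc(/C=C/c4cc(O)cc(O)c4)cc(O)c3O[C@H]2CO)cc(OC)c1O | target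

**Totals**
Total step count: 9. Longest linear sequence: 6 (steps 1, 3, 6, 7, 8, 9).

**Three steps most likely to fail**

Step 6 (cycloaddition). The sense and size of the π-facial bias from the dioxolane is a model-based prediction, and the quinone can dimerise before it is trapped. If the syn adduct turns out to be the major one, the controller is changed, not the conditions. The fallback sets out from 2 and uses the mirror-image chiral-pool aldehyde (R)-2,2-dimethyl-1,3-dioxolane-4-carbaldehyde F1 (D-mannitol series). Wittig methylenation of it gives (S)-4-ethenyl-2,2-dimethyl-1,3-dioxolane F2. Heck coupling of that with 2 gives the (4S,E)-styryl dioxolane F3. The same Ag2O-mediated cycloaddition with 9 (through 10) then gives the (2S,3R,4′R) adduct F4 as the major isomer. Periodic acid takes F4 through the (1R)-diol F5 to aldehyde 13, where the fallback rejoins the route, because the epimeric dioxolane carbon is excised.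

Step 3 (Heck on a volatile, non-activated allylic acetal alkene). Oxidative addition of the electron-rich bromide may be slow, and branched or enol-ether products are possible. The fallback sets out from 2 and 4 and builds the alkene by metathesis instead. Suzuki vinylation of 2 (vinylboronic acid pinacol ester, Pd(dppf)Cl2, K2CO3, dioxane–H2O) gives 5-ethenyl-1,3-dimethoxy-2-(methoxymethoxy)benzene F6. Cross-metathesis of this styrene with an excess of 4 (Grubbs II, CH2Cl2, 40 °C) gives the E-alkene and rejoins the route at 5.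

Step 9 (global acid deprotection). The product combines a p-hydroxybenzylic aryl ether, an electron-rich stilbene and a resorcinol ring that could capture formaldehyde-derived electrophiles. The fallback sets out from 14 and moves the acid step ahead of stilbene formation. HCl in MeOH–THF at rt removes both MOM groups to give (2S,3S)-7-bromo-2-(4-hydroxy-3,5-dimethoxyphenyl)-3-(hydroxymethyl)-2,3-dihydro-1,4-benzodioxin-5-ol F7. Heck coupling of this with 15 gives the target 3′,5′-diacetate F8. Brief catalytic K2CO3 in degassed MeOH at 0 °C (AcOH quench) then removes the acetates and rejoins the route at 17.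

**Further compounds**
F1 | step 6 | (R)-2,2-dimethyl-1,3-dioxolane-4-carbaldehyde | CC1(C)OC[C@H](C=O)O1
F2 | step 6 | (S)-4-ethenyl-2,2-dimethyl-1,3-dioxolane | CC1(C)OC[C@H](C=C)O1
F3 | step 6 | (4S)-4-[(E)-2-[3,5-dimethoxy-4-(methoxymethoxy)phenyl]ethenyl]-2,2-dimethyl-1,3-dioxolane | CC1(C)OC[C@H](/C=C/c2cc(OC)c(OCOC)c(OC)c2)O1
F4 | step 6 | (2S,3R)-7-bromo-2-[3,5-dimethoxy-4-(methoxymethoxy)phenyl]-3-[(4R)-2,2-dimethyl-1,3-dioxolan-4-yl]-5-(methoxymethoxy)-2,3-dihydro-1,4-benzodioxine | COCOc1c(OC)cc([C@@H]2Oc3cc(Br)cc(OCOC)c3O[C@H]2[C@H]4COC(C)(C)O4)cc1OC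
F5 | step 6 | (1R)-1-[(2S,3S)-7-bromo-2-[3,5-dimethoxy-4-(methoxymethoxy)phenyl]-5-(methoxymethoxy)-2,3-dihydro-1,4-benzodioxin-3-yl]ethane-1,2-diol | COCOc1c(OC)cc([C@@H]2Oc3cc(Br)cc(OCOC)c3O[C@H]2[C@H](O)CO)cc1OC
F6 | step 3 | 5-ethenyl-1,3-dimethoxy-2-(methoxymethoxy)benzene | COCOc1c(OC)cc(C=C)cc1OC
F7 | step 9 | (2S,3S)-7-bromo-2-(4-hydroxy-3,5-dimethoxyphenyl)-3-(hydroxymethyl)-2,3-dihydro-1,4-benzodioxin-5-ol | COc1cc([C@@H]2Oc3cc(Br)cc(O)c3O[C@H]2CO)cc(OC)c1O
F8 | step 9 | 5-[(E)-2-[(2S,3S)-5-hydroxy-2-(4-hydroxy-3,5-dimethoxyphenyl)-3-(hydroxymethyl)-2,3-dihydro-1,4-benzodioxin-7-yl]ethenyl]-1,3-phenylene diacetate | COc1cc([C@@H]2Oc3cc(/C=C/c4cc(OC(C)=O)cc(OC(C)=O)c4)cc(O)c3O[C@H]2CO)cc(OC)c1O
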